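Numbering: butenolide O1, C2 (lactone C=O), C3 (C–OH), C4 (C–aryl), C5 (quaternary); C6 is the benzylic CH2; primed atoms belong to the dihydrobenzofuran.
Enabling feature: C6 is a CH2 held between C5' of the dihydrobenzofuran ring and quaternary C5. O1 on C5 can be read as the oxygen of a C5–C6 oxirane, and C5 and the C2 carboxyl stand cis on C3=C4.
Cuts: after the three hydrogenolysable O-protecting groups, C5'–C6 and O1–C2 are cut together, giving glycidic ester 13 and aryl Grignard reagent 22. Ester 13 is cut at C4–C5 (Stille) and C3–C4 (Claisen); 22 is cut at O1'–C2' and at the aryl–prenyl bond.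
Forward: the C2–C3–C4 chain is built, fixed as one enol triflate isomer, joined to a three-carbon allylic alcohol, epoxidised and oxidised to 13. The dihydrofuran ring closes first (step 12), the butenolide ring closes last (step 15), and one hydrogenolysis ends the route.
Stereochemistry: C5 comes from Sharpless epoxidation with D-(−)-diethyl tartrate, and its C–O bond is never broken afterwards. C2' comes from Shi epoxidation with the D-fructose-derived ketone followed by an invertive 5-exo-tet closure. The C3=C4 geometry comes from a lithium-chelated enolate.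

Key step: step 15

Remark on the chemistry: the C2 carboxyl is carried as a tert-butyl ester. A methyl ester cis to the free CH2OH of 9 and 10 would be expected to close a six-membered lactone before the oxirane exists. tert-Butoxide is then the group expelled in step 15.
Assumption: 1, 2, 4, 7, 14, 15 and all reagents named are taken to be commercial.

Step 1
Reactants: 1 benzyl alcohol; 2 tert-butyl bromoacetate
Product: 3 tert-butyl 2-(benzyloxy)acetate
Conditions: NaH, THF, 0 → 23 °C
Reagents that add atoms: none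
Why: Williamson ether synthesis in which sodium benzyl oxide displaces the activated primary bromide while the tert-butyl ester resists transesterification.

Step 2
Reactants: 3 tert-butyl 2-(benzyloxy)acetate; 4 methyl 4-(benzyloxy)benzoate
Product: 5 tert-butyl 2-(benzyloxy)-3-[4-(benzyloxy)phenyl]-3-oxopropanoate (racemic and configurationally labile)
Conditions: LiN(SiMe3)2 (2.2 equiv), THF, −78 → 0 °C
Reagents that add atoms: none
Why: Crossed Claisen condensation in which the lithium enolate of 3, slow to self-condense as a tert-butyl ester, acylates on the non-enolisable benzoate 4, and deprotonation of the β-keto ester by the second equivalent of base drives the equilibrium.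

Step 3
Reactants: 5 β-keto ester
Product: 6 tert-butyl (2E)-2-(benzyloxy)-3-[4-(benzyloxy)phenyl]-3-(trifluoromethylsulfonyloxy)prop-2-enoate (OTf cis to the ester)
Conditions: Tf2O, Et3N, LiOTf, CH2Cl2, 0 °C
Reagents that add atoms: trifluoromethanesulfonic anhydride, O=S(=O)(OS(=O)(=O)C(F)(F)F)C(F)(F)F
Why: Chelation-controlled enol triflation of a β-keto ester, in which lithium holds both carbonyl oxygens of the enolate on one side so that O-sulfonylation should place OTf cis to the ester (E by CIP because OBn outranks the ester carbon), the geometry that lactonisation needs later.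

Step 4
Reactants: 7 propargyl alcohol
Product: 8 2-(tributylstannyl)prop-2-en-1-ol
Conditions: Bu3SnH, Mo(CO)3(CNtBu)3 (2 mol %), hydroquinone, THF, 55 °C
Reagents that add atoms: tributyltin hydride, CCCC[SnH](CCCC)CCCC
Why: Molybdenum-catalysed hydrostannation of a propargylic alcohol, a syn addition of Sn–H that is known to put tin on the internal alkyne carbon next to the oxygenated carbon.

Step 5
Reactants: 6 enol triflate; 8 2-(tributylstannyl)prop-2-en-1-ol
Product: 9 tert-butyl (2E)-2-(benzyloxy)-3-[4-(benzyloxy)phenyl]-4-(hydroxymethyl)penta-2,4-dienoate (new alkenyl group cis to the ester)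
Conditions: Pd(PPh3)4 (10 mol %), CuCl, LiCl, DMSO, 23 → 60 °C
Reagents that add atoms: none
Why: Stille coupling under the CuCl/LiCl protocol devised for congested 1-substituted vinylstannanes and enol triflates, in which oxidative addition and reductive elimination proceed with retention so the C3=C4 geometry should be kept, and the tert-butyl ester keeps the free CH2OH from lactonising.

Step 6
Reactants: 9 dienyl alcohol
Product: 10 tert-butyl (2E)-2-(benzyloxy)-3-[4-(benzyloxy)phenyl]-3-[(2R)-2-(hydroxymethyl)oxiran-2-yl]prop-2-enoate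
Conditions: Ti(OiPr)4 (20 mol %), D-(−)-diethyl tartrate (26 mol %), tBuOOH, 4 Å MS, CH2Cl2, −20 °C
Reagents that add atoms: tert-butyl hydroperoxide, CC(C)(C)OO
Why: Katsuki–Sharpless asymmetric epoxidation, in which only the 1,1-disubstituted alkene is allylic to the titanium-bound hydroxyl and D-(−)-diethyl tartrate directs oxygen to the face that gives the R epoxy alcohol, the sense established for 2-substituted allylic alcohols, so that C5 is set here.

Step 7
Reactants: 10 epoxy alcohol
Product: 12 (2S)-2-{(1E)-2-(benzyloxy)-1-[4-(benzyloxy)phenyl]-3-tert-butoxy-3-oxoprop-1-en-1-yl}oxirane-2-carboxylic acid, via epoxy aldehyde 11 (not isolated)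
Conditions: 2,2,6,6-tetramethylpiperidin-1-oxyl (TEMPO, 20 mol %), PhI(OAc)2 (2.5 equiv), MeCN/H2O, 0 → 23 °C
Reagents that add atoms: water, O
Why: Oxoammonium oxidation of a primary alcohol in aqueous acetonitrile runs through aldehyde 11 and its hydrate to the acid and should spare the oxirane, enol ether and benzyl ethers, with C5 keeping its geometry and becoming S only because the carboxyl carbon now outranks C6.

Step 8
Reactants: 12 glycidic acid
Product: 13 methyl (2S)-2-{(1E)-2-(benzyloxy)-1-[4-(benzyloxy)phenyl]-3-tert-butoxy-3-oxoprop-1-en-1-yl}oxirane-2-carboxylate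
Conditions: Me3SiCHN2, toluene/MeOH, 0 °C
Reagents that add atoms: (trimethylsilyl)diazomethane, C[Si](C)(C)C=[N+]=[N-]
Why: Esterification of a carboxylic acid with (trimethylsilyl)diazomethane in methanol, which is neutral and free of nucleophilic halide so that the oxirane should stay closed.

Step 9
Reactants: 14 4-bromophenol; 15 1-bromo-3-methylbut-2-ene (prenyl bromide)
Product: 16 4-bromo-2-(3-methylbut-2-en-1-yl)phenol
Conditions: NaH, toluene, 0 → 23 °C
Reagents that add atoms: none
Why: ortho-C-Alkylation of a sodium phenoxide in a non-polar solvent, where the tight ion pair shields oxygen, the para position is blocked by bromine, and any O-prenyl ether is removed by chromatography.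

Step 10
Reactants: 16 4-bromo-2-prenylphenol
Product: 17 [4-bromo-2-(3-methylbut-2-en-1-yl)phenoxy](tert-butyl)dimethylsilane
Conditions: TBSCl, imidazole, DMF, 23 °C
Reagents that add atoms: tert-butyldimethylsilyl chloride, CC(C)(C)[Si](C)(C)Cl
Why: Standard silylation of a phenol, which keeps the ring from being oxidised in the next step and postpones ring closure until the epoxide is complete.

Step 11
Reactants: 17 silyl ether
Product: 18 (4-bromo-2-{[(2R)-3,3-dimethyloxiran-2-yl]methyl}phenoxy)(tert-butyl)dimethylsilane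
Conditions: 1,2:4,5-di-O-isopropylidene-β-D-erythro-hexo-2,3-diulo-2,6-pyranose (D-fructose-derived Shi ketone, 30 mol %), Oxone (2KHSO5·KHSO4·K2SO4), K2CO3, Bu4NHSO4, MeCN/CH2(OMe)2/aq Na2B4O7 buffer, 0 °C
Reagents that add atoms: potassium peroxymonosulfate, [K+].[O-]S(=O)(=O)OO
Why: Shi asymmetric epoxidation, in which the dioxirane of the D-fructose-derived ketone meets the trisubstituted alkene in a spiro transition state and should give the R epoxide, the sense known for trans-disubstituted and trisubstituted alkenes.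

Step 12
Reactants: 18 epoxy silyl ether
Product: 20 2-[(2S)-5-bromo-2,3-dihydro-1-benzofuran-2-yl]propan-2-ol, via epoxy phenoxide 19 (not isolated)
Conditions: Bu4NF, THF, 0 → 23 °C
Reagents that add atoms: none
Why: Fluoride desilylation frees phenoxide 19, which opens the oxirane at its less substituted carbon in a 5-exo-tet SN2 reaction with inversion (R epoxide to S at C2'), the base-mediated mode that leads to 2-(2-hydroxypropan-2-yl)dihydrobenzofurans rather than chromanols.

Step 13
Reactants: 20 tertiary alcohol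
Product: 21 (2S)-2-{2-[(benzyloxy)methoxy]propan-2-yl}-5-bromo-2,3-dihydro-1-benzofuran
Conditions: BnOCH2Cl, iPr2NEt, Bu4NI (10 mol %), CH2Cl2, 40 °C
Reagents that add atoms: benzyl chloromethyl ether, ClCOCc1ccccc1
Why: Alkylation of the hindered tertiary alcohol with a reactive α-chloro ether under iodide catalysis gives an acetal that tolerates magnesium and organocopper reagents and leaves together with the benzyl ethers in step 16.

Step 14
Reactants: 21 aryl bromide
Product: 22 [(2S)-2-{2-[(benzyloxy)methoxy]propan-2-yl}-2,3-dihydro-1-benzofuran-5-yl]magnesium bromide (titrated THF solution, used directly)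
Conditions: Mg turnings (I2-activated), THF, 45 °C
Reagents that add atoms: magnesium, [Mg]
Why: Grignard formation by direct insertion of magnesium into an aryl bromide, to which the ring ether, the acetal and the C2' stereocentre are inert.

Step 15
Reactants: 13 methyl (2S)-glycidate; 22 aryl Grignard reagent
Product: 24 methyl (2R)-4-(benzyloxy)-3-[4-(benzyloxy)phenyl]-2-{[(2S)-2-{2-[(benzyloxy)methoxy]propan-2-yl}-2,3-dihydro-1-benzofuran-5-yl]methyl}-5-oxo-2,5-dihydrofuran-2-carboxylate, via ring-opened magnesium alkoxide 23 (not isolated)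
Conditions: CuI (15 mol %), THF, 22 (1.4 equiv) added slowly at −40 °C, then → 23 °C
Reagents that add atoms: none
Why: Transmetalation of 22 to CuI gives an arylcuprate that displaces the oxirane oxygen at the unsubstituted C6 in an SN2 manner (oxidative addition to a trivalent copper species, then reductive elimination), forming the C5'–C6 bond and alkoxide 23. The closest known chemistry is the copper-catalysed Grignard opening of terminal 2,2-disubstituted oxiranes and 2-substituted glycidic esters at CH2, joined to the familiar lactonisation of a released alkoxide onto a nearby ester. Because C5 and the C2 ester are cis on C3=C4, the C5 alkoxide adds to the tert-butyl ester carbonyl in a 5-exo-trig acyl substitution, expels tert-butoxide and closes the butenolide through O1–C2. No stereocentre is created: the C5–O1 bond is never broken, so the configuration from step 6 is carried over and only the descriptor changes from S to R as C6 drops in rank. The step needs attack at C6 rather than at C5, at C3 (SN2') or at an ester carbonyl; C5 is quaternary, C3 is fully substituted and is the α-carbon of an acrylate, the C2 ester is a hindered conjugated tert-butyl ester, the methyl ester sits on a quaternary carbon, and slow addition at low temperature keeps the free Grignard reagent scarce. Any minor enantiomer of either partner ends up as a diastereomer of 24 and can be removed at this stage.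

Step 16
Reactants: 24 protected butenolide
Product: 26 methyl (2R)-4-hydroxy-3-(4-hydroxyphenyl)-2-{[(2S)-2-(2-hydroxypropan-2-yl)-2,3-dihydro-1-benzofuran-5-yl]methyl}-5-oxo-2,5-dihydrofuran-2-carboxylate (CNP0280395.1), via hydroxymethyl acetal 25 (not isolated)
Conditions: H2 (1 atm), Pd(OH)2/C, EtOAc/MeOH, 23 °C
Reagents that add atoms: none
Why: Catalytic hydrogenolysis cleaves the aryl benzyl ether, the enol benzyl ether and the benzyl part of the acetal, hemiacetal 25 then loses formaldehyde, and the tetrasubstituted conjugated C3=C4 bond and both stereocentres are not expected to be touched.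

Compound list
1 | benzyl alcohol | OCc1ccccc1 | starting material
2 | tert-butyl bromoacetate | BrCC(=O)OC(C)(C)C | starting material
3 | tert-butyl 2-(benzyloxy)acetate | CC(C)(C)OC(=O)COCc1ccccc1 | intermediate
4 | methyl 4-(benzyloxy)benzoate | COC(=O)c1ccc(OCc2ccccc2)cc1 | starting material
5 | tert-butyl 2-(benzyloxy)-3-[4-(benzyloxy)phenyl]-3-oxopropanoate (racemic) | CC(C)(C)OC(=O)C(OCc1ccccc1)C(=O)c1ccc(OCc2ccccc2)cc1 | intermediate
6 | tert-butyl (2E)-2-(benzyloxy)-3-[4-(benzyloxy)phenyl]-3-(trifluoromethylsulfonyloxy)prop-2-enoate | FC(F)(F)S(=O)(=O)O/C(c1ccc(OCc2ccccc2)cc1)=C(/OCc1ccccc1)C(=O)OC(C)(C)C | intermediate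
7 | propargyl alcohol | C#CCO | starting material
8 | 2-(tributylstannyl)prop-2-en-1-ol | C=C(CO)[Sn](CCCC)(CCCC)CCCC | intermediate
9 | tert-butyl (2E)-2-(benzyloxy)-3-[4-(benzyloxy)phenyl]-4-(hydroxymethyl)penta-2,4-dienoate | C=C(CO)/C(c1ccc(OCc2ccccc2)cc1)=C(/OCc1ccccc1)C(=O)OC(C)(C)C | intermediate
10 | tert-butyl (2E)-2-(benzyloxy)-3-[4-(benzyloxy)phenyl]-3-[(2R)-2-(hydroxymethyl)oxiran-2-yl]prop-2-enoate | OC[C@@]1(CO1)/C(c1ccc(OCc2ccccc2)cc1)=C(/OCc1ccccc1)C(=O)OC(C)(C)C | intermediate
11 | tert-butyl (2E)-2-(benzyloxy)-3-[4-(benzyloxy)phenyl]-3-[(2S)-2-formyloxiran-2-yl]prop-2-enoate | O=C[C@@]1(CO1)/C(c1ccc(OCc2ccccc2)cc1)=C(/OCc1ccccc1)C(=O)OC(C)(C)C | intermediate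
12 | (2S)-2-{(1E)-2-(benzyloxy)-1-[4-(benzyloxy)phenyl]-3-tert-butoxy-3-oxoprop-1-en-1-yl}oxirane-2-carboxylic acid | OC(=O)[C@@]1(CO1)/C(c1ccc(OCc2ccccc2)cc1)=C(/OCc1ccccc1)C(=O)OC(C)(C)C | intermediate
13 | methyl (2S)-2-{(1E)-2-(benzyloxy)-1-[4-(benzyloxy)phenyl]-3-tert-butoxy-3-oxoprop-1-en-1-yl}oxirane-2-carboxylate | COC(=O)[C@@]1(CO1)/C(c1ccc(OCc2ccccc2)cc1)=C(/OCc1ccccc1)C(=O)OC(C)(C)C | intermediate
14 | 4-bromophenol | Oc1ccc(Br)cc1 | starting material
15 | 1-bromo-3-methylbut-2-ene | CC(C)=CCBr | starting material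
16 | 4-bromo-2-(3-methylbut-2-en-1-yl)phenol | CC(C)=CCc1cc(Br)ccc1O | intermediate
17 | [4-bromo-2-(3-methylbut-2-en-1-yl)phenoxy](tert-butyl)dimethylsilane | CC(C)=CCc1cc(Br)ccc1O[Si](C)(C)C(C)(C)C | intermediate
18 | (4-bromo-2-{[(2R)-3,3-dimethyloxiran-2-yl]methyl}phenoxy)(tert-butyl)dimethylsilane | CC1(C)O[C@@H]1Cc1cc(Br)ccc1O[Si](C)(C)C(C)(C)C | intermediate
19 | tetrabutylammonium 4-bromo-2-{[(2R)-3,3-dimethyloxiran-2-yl]methyl}phenoxide | CC1(C)O[C@@H]1Cc1cc(Br)ccc1[O-].CCCC[N+](CCCC)(CCCC)CCCC | intermediate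
20 | 2-[(2S)-5-bromo-2,3-dihydro-1-benzofuran-2-yl]propan-2-ol | Brc1ccc2c(c1)C[C@@H](C(C)(C)O)O2 | intermediate
21 | (2S)-2-{2-[(benzyloxy)methoxy]propan-2-yl}-5-bromo-2,3-dihydro-1-benzofuran | Brc1ccc2c(c1)C[C@@H](C(C)(C)OCOCc3ccccc3)O2 | intermediate
22 | [(2S)-2-{2-[(benzyloxy)methoxy]propan-2-yl}-2,3-dihydro-1-benzofuran-5-yl]magnesium bromide | Br[Mg]c1ccc2c(c1)C[C@@H](C(C)(C)OCOCc3ccccc3)O2 | intermediate
23 | bromomagnesium alkoxide of 1-tert-butyl 5-methyl (2E,4R)-2-(benzyloxy)-3-[4-(benzyloxy)phenyl]-4-hydroxy-4-{[(2S)-2-{2-[(benzyloxy)methoxy]propan-2-yl}-2,3-dihydro-1-benzofuran-5-yl]methyl}pent-2-enedioate | COC(=O)[C@](Cc1ccc2c(c1)C[C@@H](C(C)(C)OCOCc3ccccc3)O2)(O[Mg]Br)/C(c1ccc(OCc2ccccc2)cc1)=C(/OCc1ccccc1)C(=O)OC(C)(C)C | intermediate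
24 | methyl (2R)-4-(benzyloxy)-3-[4-(benzyloxy)phenyl]-2-{[(2S)-2-{2-[(benzyloxy)methoxy]propan-2-yl}-2,3-dihydro-1-benzofuran-5-yl]methyl}-5-oxo-2,5-dihydrofuran-2-carboxylate | COC(=O)[C@]1(Cc2ccc3c(c2)C[C@@H](C(C)(C)OCOCc4ccccc4)O3)OC(=O)C(OCc2ccccc2)=C1c1ccc(OCc2ccccc2)cc1 | intermediate
25 | methyl (2R)-4-hydroxy-2-{[(2S)-2-[2-(hydroxymethoxy)propan-2-yl]-2,3-dihydro-1-benzofuran-5-yl]methyl}-3-(4-hydroxyphenyl)-5-oxo-2,5-dihydrofuran-2-carboxylate | COC(=O)[C@]1(Cc2ccc3c(c2)C[C@@H](C(C)(C)OCO)O3)OC(=O)C(O)=C1c1ccc(O)cc1 | intermediate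
26 | methyl (2R)-4-hydroxy-3-(4-hydroxyphenyl)-2-{[(2S)-2-(2-hydroxypropan-2-yl)-2,3-dihydro-1-benzofuran-5-yl]methyl}-5-oxo-2,5-dihydrofuran-2-carboxylate | COC(=O)[C@]1(Cc2ccc3c(c2)C[C@@H](C(C)(C)O)O3)OC(=O)C(O)=C1c1ccc(O)cc1 | target

Total step count: 16.
Longest linear sequence: 9 (steps 1, 2, 3, 5, 6, 7, 8, 15, 16). The Grignard branch contributes 8 (steps 9–16).

Steps most likely to fail

Step 15. Free Grignard reagent may add to the methyl ester beside the oxirane. Bromide may open the oxirane, and the halohydrin alkoxide would then lactonise irreversibly. Expulsion of tert-butoxide may also lag behind.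
- The fallback takes the ester away from the oxirane and performs the opening one oxidation level lower.
- It sets out from epoxy alcohol 10. Silylation (TBSCl, imidazole) would give the tert-butyldimethylsilyl ether of the epoxy alcohol F1.
- Reagent 22 with CuI opens it at C6 to the ring-opened magnesium alkoxide F2, which lactonises to the 5-(silyloxymethyl)butenolide F3.
- HF·pyridine frees the primary alcohol F4. This is oxidised at once with TEMPO/PhI(OAc)2 in aqueous MeCN, before acyl migration can set in, through the C5 aldehyde F5 to the C5 carboxylic acid F6.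
- Me3SiCHN2 brings the material back to the route at 24.

Step 5. Transmetalation between two congested partners may be slow. Protodestannylation, cine substitution, loss of the triflate or scrambling of the alkene geometry at the alkenylpalladium stage could then take over.
- The fallback installs a smaller, unfunctionalised three-carbon unit with boron and adds the oxygen later by C–H oxidation.
- It sets out from enol triflate 6. Suzuki–Miyaura coupling with commercial isopropenylboronic acid pinacol ester (Pd(dppf)Cl2, K3PO4, dioxane/H2O) would give the isopropenyl dienoate F7.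
- Allylic oxidation of its only allylic methyl group with SeO2 (catalytic)/tBuOOH (ene reaction, then [2,3]-shift) returns to the route at 9.

Step 6. The very bulky 2-substituent may cause poor facial selectivity or low rate, and the titanium alkoxide may open the tertiary allylic oxirane.
- The fallback replaces hydroxyl-directed metal catalysis by iminium catalysis.
- It sets out from 9. MnO2 oxidation would give the 2-substituted acrolein F8.
- Epoxidation with aqueous H2O2 and a diphenylprolinol silyl ether is a known reaction of α-substituted acroleins and gives epoxy aldehyde 11, which is isolated in this variant. The catalyst is 2-[diphenyl(trimethylsilyloxy)methyl]pyrrolidine, with the enantiomer chosen so that the S aldehyde results.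
- Pinnick oxidation (NaClO2, NaH2PO4, 2-methylbut-2-ene) rejoins the route at acid 12.

Further compounds
F1 | step 15 | tert-butyl (2E)-2-(benzyloxy)-3-[4-(benzyloxy)phenyl]-3-[(2S)-2-{[(tert-butyldimethylsilyl)oxy]methyl}oxiran-2-yl]prop-2-enoate | CC(C)(C)[Si](C)(C)OC[C@@]1(CO1)/C(c1ccc(OCc2ccccc2)cc1)=C(/OCc1ccccc1)C(=O)OC(C)(C)C
F2 | step 15 | bromomagnesium alkoxide from opening of F1 at C6 by 22 (C5 geometry as in 23) | CC(C)(C)[Si](C)(C)OC[C@](Cc1ccc2c(c1)C[C@@H](C(C)(C)OCOCc3ccccc3)O2)(O[Mg]Br)/C(c1ccc(OCc2ccccc2)cc1)=C(/OCc1ccccc1)C(=O)OC(C)(C)C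
F3 | step 15 | (5R)-3-(benzyloxy)-4-[4-(benzyloxy)phenyl]-5-{[(2S)-2-{2-[(benzyloxy)methoxy]propan-2-yl}-2,3-dihydro-1-benzofuran-5-yl]methyl}-5-{[(tert-butyldimethylsilyl)oxy]methyl}furan-2(5H)-one | CC(C)(C)[Si](C)(C)OC[C@]1(Cc2ccc3c(c2)C[C@@H](C(C)(C)OCOCc4ccccc4)O3)OC(=O)C(OCc2ccccc2)=C1c1ccc(OCc2ccccc2)cc1
F4 | step 15 | (5R)-3-(benzyloxy)-4-[4-(benzyloxy)phenyl]-5-{[(2S)-2-{2-[(benzyloxy)methoxy]propan-2-yl}-2,3-dihydro-1-benzofuran-5-yl]methyl}-5-(hydroxymethyl)furan-2(5H)-one | OC[C@]1(Cc2ccc3c(c2)C[C@@H](C(C)(C)OCOCc4ccccc4)O3)OC(=O)C(OCc2ccccc2)=C1c1ccc(OCc2ccccc2)cc1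
F5 | step 15 | (2R)-4-(benzyloxy)-3-[4-(benzyloxy)phenyl]-2-{[(2S)-2-{2-[(benzyloxy)methoxy]propan-2-yl}-2,3-dihydro-1-benzofuran-5-yl]methyl}-5-oxo-2,5-dihydrofuran-2-carbaldehyde | O=C[C@]1(Cc2ccc3c(c2)C[C@@H](C(C)(C)OCOCc4ccccc4)O3)OC(=O)C(OCc2ccccc2)=C1c1ccc(OCc2ccccc2)cc1
F6 | step 15 | (2R)-4-(benzyloxy)-3-[4-(benzyloxy)phenyl]-2-{[(2S)-2-{2-[(benzyloxy)methoxy]propan-2-yl}-2,3-dihydro-1-benzofuran-5-yl]methyl}-5-oxo-2,5-dihydrofuran-2-carboxylic acid | OC(=O)[C@]1(Cc2ccc3c(c2)C[C@@H](C(C)(C)OCOCc4ccccc4)O3)OC(=O)C(OCc2ccccc2)=C1c1ccc(OCc2ccccc2)cc1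
F7 | step 5 | tert-butyl (2Z)-2-(benzyloxy)-3-[4-(benzyloxy)phenyl]-4-methylpenta-2,4-dienoate (same spatial arrangement as 9) | C=C(C)/C(c1ccc(OCc2ccccc2)cc1)=C(/OCc1ccccc1)C(=O)OC(C)(C)C
F8 | step 6 | tert-butyl (2E)-2-(benzyloxy)-3-[4-(benzyloxy)phenyl]-4-formylpenta-2,4-dienoate | C=C(C=O)/C(c1ccc(OCc2ccccc2)cc1)=C(/OCc1ccccc1)C(=O)OC(C)(C)C
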